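**Conventions.** Oxane locants: O1, C2 (carries ring A, the 3,4‑dihydroxy‑5‑methoxyphenyl group), C4 (OH), C6 (carries the CH2CH2–ring B chain; ring B is 4‑hydroxy‑3‑methoxyphenyl). Open‑chain compounds use heptane locants, C1 on ring A and C7 on ring B, so heptane C1/C3/C5 are oxane C2/C4/C6. The target 13 is (2S,4S,6S): ring A and the side chain are cis and equatorial, and the C4 hydroxyl is trans to both and axial.

**Assumption.** [RuCl(p‑cymene)((S)‑BINAP)]Cl is taken to reduce diketone 7 with the facial sense known for simple acyclic β‑diketones ((R)‑BINAP gives (R,R)‑pentane‑2,4‑diol), the CH2CH2Ar groups standing in for methyl.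

## The problem

The target is a 1,7‑diarylheptanoid in which the C1 and C5 oxygens are one atom. It is a 2,4,6‑trisubstituted oxane with a free alcohol at C4, ring A directly on C2 and ring B two carbons away from C6. The chain is a consonant 1,3,5‑trioxygenated array, so its C–C bonds are easy; the difficulty is stereochemical and chemoselective. C6 can control C2 through the ring, because cis‑2,6 is the diequatorial arrangement. Nothing in the ring favours the axial C4 hydroxyl, which must come from kinetic control or from an inversion. The two chain ends differ by a single phenolic OH, so the open‑chain 3,5‑diols are nearly symmetric: the anti‑diol is close to C2‑symmetric and the syn‑diol (the one that maps directly onto the target) is close to meso. This decides what one catalyst can set in one operation. The fragile groups are the catechol of ring A (oxidants, base, air) and the O1–C2 bond, a para‑hydroxybenzyl ether that ionises in acid and can be hydrogenolysed. That same lability makes C2 the one stereocentre that can be set by equilibration.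

## Retrosynthesis

**13 ⇒ 12.** The two aryl O–benzyl bonds (ring A O3, ring B O4) are cut last. Benzyl is chosen because its removal is neutral and spares the acid‑labile O1–C2 bond. The pattern leaves ring A O4 free throughout, which is the one phenol the key step needs.

**12 ⇒ 11 ⇒ 10.** The C4–O bond is cut and re‑made with inversion (Mitsunobu ester 11, then ester cleavage). Accepting this inversion lets the ring precursor be the all‑cis alcohol 10 and hence the acyclic precursor be an anti‑diol. An anti‑diol is what a single catalyst can deliver from a symmetric‑looking diketone; the syn‑diol is not (see Alternative 3).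

**10 ⇒ 9 ⇒ 8 (key disconnection).** The O1–C2 bond is cut. The enabling feature is that C2 is benzylic and para to the free 4‑OH of ring A, so the bond is the 1,6‑adduct of O5–H to para‑quinone methide 9. Compound 9 arises from phenol 8 by loss of two hydrogens, with C1 starting as a plain CH2. Cutting here, and not at C2–C3 (Prins) or at the ketone level (oxa‑Michael), removes a ring and a stereocentre and leaves an acyclic diol with no benzylic oxygen. The forward step must oxidise ring A only, close with O5 and not O3, and give the 2,6‑cis isomer. These are secured by the benzyl ether on ring B, by ring size, and by reversibility of the addition.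

**8 ⇒ 7.** The C3–H and C5–H bonds are cut (Noyori asymmetric hydrogenation). In diketone 7 the two carbonyls each sit between CH2 and CH2CH2Ar and look the same to the catalyst, so both are reduced with the same sense to the anti‑(3S,5S)‑diol. The catalyst never has to tell the carbonyls apart, because in an anti‑diol either hydroxyl closes to the same relative configuration; the ring A phenol alone decides which one ends up in the ring. One operation sets two stereocentres, and the diol is expected to be essentially enantiopure because a wrong‑sense reduction gives the separable syn diastereomer.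

**7 ⇒ 6 ⇒ 5 + 2; 5 ⇒ 3 + 4.** The C1–C2 and C6–C7 bonds are traced to alkenes and cut by two aldol condensations on the terminal methyls of acetylacetone 3, first with aldehyde 4 and then with aldehyde 2. All seven chain carbons and both arenes come from three commercial compounds. The forward steps need condensation at the methyl groups (boron chelation) and alkene hydrogenation that spares benzyl ethers.

**2 ⇒ 1.** The O3–benzyl bond of ring A is cut; 5‑hydroxyvanillin 1 is benzylated at the phenoxide that is not conjugated to the aldehyde.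

## Roads not taken

**Alternative 1:** (the most obvious) Cut O1–C2 at the ketone oxidation level. The (1E,5S)‑5‑hydroxy enone A1 would close by intramolecular oxa‑Michael addition to the cis‑oxan‑4‑one A2, and a bulky hydride would give the axial alcohol 12.
- A1 needs a regiodefined, enantioenriched β‑hydroxy ketone built linearly (asymmetric step, homologation, olefination with 2). That is a longer run‑up than two condensations on 3, and only one stereocentre is bought by the asymmetric step.
- The enone of A1 is a vinylogous ester of the para‑oxygenated ring A (a vinylogous carboxylate once the phenol is deprotonated), so it is a poor acceptor.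
- In A2 both ring C–O bonds are β to the carbonyl. Retro‑oxa‑Michael opening on the C6 side erases the only catalyst‑set stereocentre. In the chosen route C4 is never a carbonyl once stereocentres exist.

**Alternative 2:** Cut O1–C2 and C2–C3 (Prins cyclisation). The (3S)‑homoallylic alcohol A3 and aldehyde 2 under acid would give, after ester cleavage, the same all‑cis alcohol 10.
- The oxocarbenium ion from an aldehyde carrying a para‑oxygen donor is prone to 2‑oxonia‑Cope rearrangement and to benzylic ionisation. Both exchange the substituents and erode the configuration of A3.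
- The route still ends at the equatorial alcohol, so the inversion is not saved.
- A3 needs its own aldehyde synthesis and asymmetric allylation.

**Alternative 3:** Keep the quinone methide ring closure but feed it the syn‑(3R,5S)‑diol A5, made by 1,3‑syn reduction (Narasaka–Prasad) of the (5S)‑β‑hydroxy ketone A4. This would give 12 directly with no inversion.
- A5 is the near‑meso diol. Catalyst‑controlled reduction of 7 cannot give it, so A4 must be built regiodefined by an asymmetric methyl‑ketone aldol between a ring A ketone and a ring B aldehyde. Each partner needs several homologation and protection steps, and acetate‑type aldols are among the less selective asymmetric aldols.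
- The two carbinol centres are then set in two separate steps after a longer run‑up. This costs more than the two steps of the Mitsunobu pair.

Key step: step 6

## Route

Step 1
Reactants: 1 3,4‑dihydroxy‑5‑methoxybenzaldehyde (5‑hydroxyvanillin)
Product: 2 3‑(benzyloxy)‑4‑hydroxy‑5‑methoxybenzaldehyde
Conditions: NaH (2.2 equiv), DMSO, rt; BnBr (1.0 equiv), rt; aq. HCl work‑up
Reagents that add atoms: benzyl bromide, BrCc1ccccc1
Why: Williamson ether synthesis on the dianion; the O4 phenoxide is para to the formyl group, delocalised and flanked on both sides, so the more basic meta phenoxide O3 should be alkylated first; no stereocentre.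

Step 2
Reactants: 3 pentane‑2,4‑dione (acetylacetone, 3 equiv); 4 4‑(benzyloxy)‑3‑methoxybenzaldehyde
Product: 5 (5E)‑6‑[4‑(benzyloxy)‑3‑methoxyphenyl]hex‑5‑ene‑2,4‑dione
Conditions: B2O3, EtOAc, 70 °C; then 4, B(OBu)3, n‑BuNH2 (cat., slow addition), 70 °C; then 1 M HCl, 60 °C
Reagents that add atoms: none
Why: Boron‑mediated aldol condensation of the curcuminoid type; chelation of the enolised diketone to boron masks C3, so condensation occurs at a terminal methyl, and excess 3 limits double condensation; dehydration to the conjugated enone gives the E alkene.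

Step 3
Reactants: 5 (5E)‑6‑[4‑(benzyloxy)‑3‑methoxyphenyl]hex‑5‑ene‑2,4‑dione; 2 3‑(benzyloxy)‑4‑hydroxy‑5‑methoxybenzaldehyde
Product: 6 (1E,6E)‑1‑[3‑(benzyloxy)‑4‑hydroxy‑5‑methoxyphenyl]‑7‑[4‑(benzyloxy)‑3‑methoxyphenyl]hepta‑1,6‑diene‑3,5‑dione
Conditions: B2O3, EtOAc–DMF, 70 °C; then 2, B(OBu)3, n‑BuNH2 (cat.), 70 °C; then 1 M HCl, 60 °C
Reagents that add atoms: none
Why: Second boron‑mediated aldol condensation at the remaining methyl of 5; free para‑hydroxybenzaldehydes are standard partners in this reaction (vanillin itself), so the phenol of 2 needs no protection.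

Step 4
Reactants: 6 (1E,6E)‑1‑[3‑(benzyloxy)‑4‑hydroxy‑5‑methoxyphenyl]‑7‑[4‑(benzyloxy)‑3‑methoxyphenyl]hepta‑1,6‑diene‑3,5‑dione
Product: 7 1‑[3‑(benzyloxy)‑4‑hydroxy‑5‑methoxyphenyl]‑7‑[4‑(benzyloxy)‑3‑methoxyphenyl]heptane‑3,5‑dione
Conditions: H2 (1 atm), 10% Pd/C, Ph2S (cat.), THF–EtOAc, rt
Reagents that add atoms: none
Why: Heterogeneous hydrogenation of the two conjugated C=C bonds; sulfide‑poisoned Pd/C is known to reduce alkenes while sparing aryl benzyl ethers and ketones.

Step 5
Reactants: 7 1‑[3‑(benzyloxy)‑4‑hydroxy‑5‑methoxyphenyl]‑7‑[4‑(benzyloxy)‑3‑methoxyphenyl]heptane‑3,5‑dione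
Product: 8 (3S,5S)‑1‑[3‑(benzyloxy)‑4‑hydroxy‑5‑methoxyphenyl]‑7‑[4‑(benzyloxy)‑3‑methoxyphenyl]heptane‑3,5‑diol
Conditions: [RuCl(p‑cymene)((S)‑BINAP)]Cl (1 mol%), H2 (80 atm), MeOH–CH2Cl2, 50 °C
Reagents that add atoms: none
Why: Noyori asymmetric hydrogenation of a β‑diketone; both C3 and C5 are set by the catalyst with the same sense (the second reduction reinforced by the ruthenium‑bound hydroxyl), giving the anti‑diol, and a wrong‑sense event ends as the separable syn diastereomer; phenol and benzyl ethers are tolerated.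

Step 6
Reactants: 8 (3S,5S)‑1‑[3‑(benzyloxy)‑4‑hydroxy‑5‑methoxyphenyl]‑7‑[4‑(benzyloxy)‑3‑methoxyphenyl]heptane‑3,5‑diol
Product: 10 (2S,4R,6S)‑2‑[3‑(benzyloxy)‑4‑hydroxy‑5‑methoxyphenyl]‑6‑{2‑[4‑(benzyloxy)‑3‑methoxyphenyl]ethyl}oxan‑4‑ol, via para‑quinone methide 9 (not isolated)
Conditions: Ag2O (3 equiv), CH2Cl2, rt, dark; filter (Celite); then camphorsulfonic acid (5 mol%), CH2Cl2, 0 °C to rt
Reagents that add atoms: none
Why: Ag2O oxidises the only free phenol (ring A; its two ortho positions carry OMe and OBn, which shuts off radical coupling) to the para‑quinone methide 9 with loss of a C1–H, and after the silver is filtered off the acid protonates the dienone oxygen so that O5–H adds to C1 (1,6‑oxa‑addition), restoring the arene. The closest known reaction type is the oxidative cyclisation of para‑hydroxyphenyl alkanols to 2‑aryl cyclic ethers through quinone methides. The oxane closes in the 6‑exo‑trig mode; attack by O3 would be 4‑exo and should not compete. The new stereocentre, oxane C2, is set under thermodynamic control: the product is a para‑hydroxybenzyl ether that re‑ionises under the acid, so both alkene isomers of 9 and both C2 epimers should drain into the chair with ring A, the C4 hydroxyl and the C6 side chain all equatorial, the C6 centre from step 5 being the controlling element. Chemoselectivity between the arenes is secured by the benzyl ether on ring B (no free phenol, no quinone methide); selectivity between the hydroxyls is secured by ring size, and since the diol is anti either hydroxyl would give the same relative configuration. Removing Ag2O before the acid is added keeps the oxidant away from the product, whose C2–H is again para‑benzylic. The C4 descriptor changes from S in 8 to R in 10 only because the CIP priorities change on ring closure; no bond at that carbon is touched.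

Step 7
Reactants: 10 (2S,4R,6S)‑2‑[3‑(benzyloxy)‑4‑hydroxy‑5‑methoxyphenyl]‑6‑{2‑[4‑(benzyloxy)‑3‑methoxyphenyl]ethyl}oxan‑4‑ol
Product: 11 (2S,4S,6S)‑2‑[3‑(benzyloxy)‑4‑hydroxy‑5‑methoxyphenyl]‑6‑{2‑[4‑(benzyloxy)‑3‑methoxyphenyl]ethyl}oxan‑4‑yl 4‑nitrobenzoate
Conditions: 4‑nitrobenzoic acid, PPh3, DIAD, THF, 0 °C to rt
Reagents that add atoms: 4‑nitrobenzoic acid, OC(=O)c1ccc(cc1)[N+](=O)[O-]
Why: Mitsunobu reaction; SN2 displacement of the equatorial oxyphosphonium group at C4 by the carboxylate inverts C4 to the axial ester, and the carboxylic acid is far more acidic than the doubly ortho‑substituted phenol, which should therefore not compete; C2 and C6 are untouched.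

Step 8
Reactants: 11 (2S,4S,6S)‑2‑[3‑(benzyloxy)‑4‑hydroxy‑5‑methoxyphenyl]‑6‑{2‑[4‑(benzyloxy)‑3‑methoxyphenyl]ethyl}oxan‑4‑yl 4‑nitrobenzoate
Product: 12 (2S,4S,6S)‑2‑[3‑(benzyloxy)‑4‑hydroxy‑5‑methoxyphenyl]‑6‑{2‑[4‑(benzyloxy)‑3‑methoxyphenyl]ethyl}oxan‑4‑ol
Conditions: K2CO3 (cat.), MeOH, rt
Reagents that add atoms: none
Why: Base‑catalysed transesterification with acyl–oxygen cleavage, so the C4 configuration is retained; done before hydrogenolysis so that the nitro group is gone first.

Step 9
Reactants: 12 (2S,4S,6S)‑2‑[3‑(benzyloxy)‑4‑hydroxy‑5‑methoxyphenyl]‑6‑{2‑[4‑(benzyloxy)‑3‑methoxyphenyl]ethyl}oxan‑4‑ol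
Product: 13 (2S,4S,6S)‑2‑(3,4‑dihydroxy‑5‑methoxyphenyl)‑6‑[2‑(4‑hydroxy‑3‑methoxyphenyl)ethyl]oxan‑4‑ol (target)
Conditions: H2 (1 atm), 10% Pd/C, EtOAc–MeOH, rt, stopped after uptake of two equivalents
Reagents that add atoms: none
Why: Hydrogenolysis of the two aryl benzyl ethers under neutral conditions; the ring O1–C2 bond is a dialkyl‑type benzylic ether and should react much more slowly, and no stereocentre is involved.

## Compound list

1 | 3,4‑dihydroxy‑5‑methoxybenzaldehyde (5‑hydroxyvanillin) | COc1cc(C=O)cc(O)c1O | starting material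
2 | 3‑(benzyloxy)‑4‑hydroxy‑5‑methoxybenzaldehyde | COc1cc(C=O)cc(OCc2ccccc2)c1O | intermediate
3 | pentane‑2,4‑dione (acetylacetone) | CC(=O)CC(C)=O | starting material
4 | 4‑(benzyloxy)‑3‑methoxybenzaldehyde | COc1cc(C=O)ccc1OCc1ccccc1 | starting material
5 | (5E)‑6‑[4‑(benzyloxy)‑3‑methoxyphenyl]hex‑5‑ene‑2,4‑dione | CC(=O)CC(=O)/C=C/c1ccc(OCc2ccccc2)c(OC)c1 | intermediate
6 | (1E,6E)‑1‑[3‑(benzyloxy)‑4‑hydroxy‑5‑methoxyphenyl]‑7‑[4‑(benzyloxy)‑3‑methoxyphenyl]hepta‑1,6‑diene‑3,5‑dione | COc1cc(/C=C/C(=O)CC(=O)/C=C/c2cc(OCc3ccccc3)c(O)c(OC)c2)ccc1OCc1ccccc1 | intermediate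
7 | 1‑[3‑(benzyloxy)‑4‑hydroxy‑5‑methoxyphenyl]‑7‑[4‑(benzyloxy)‑3‑methoxyphenyl]heptane‑3,5‑dione | COc1cc(CCC(=O)CC(=O)CCc2cc(OCc3ccccc3)c(O)c(OC)c2)ccc1OCc1ccccc1 | intermediate
8 | (3S,5S)‑1‑[3‑(benzyloxy)‑4‑hydroxy‑5‑methoxyphenyl]‑7‑[4‑(benzyloxy)‑3‑methoxyphenyl]heptane‑3,5‑diol | COc1cc(CC[C@H](O)C[C@@H](O)CCc2cc(OCc3ccccc3)c(O)c(OC)c2)ccc1OCc1ccccc1 | intermediate
9 | 2‑(benzyloxy)‑4‑{(3S,5S)‑7‑[4‑(benzyloxy)‑3‑methoxyphenyl]‑3,5‑dihydroxyheptylidene}‑6‑methoxycyclohexa‑2,5‑dien‑1‑one (para‑quinone methide, either alkene geometry) | COc1cc(CC[C@H](O)C[C@@H](O)CC=C2C=C(OCc3ccccc3)C(=O)C(OC)=C2)ccc1OCc1ccccc1 | intermediate (not isolated)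
10 | (2S,4R,6S)‑2‑[3‑(benzyloxy)‑4‑hydroxy‑5‑methoxyphenyl]‑6‑{2‑[4‑(benzyloxy)‑3‑methoxyphenyl]ethyl}oxan‑4‑ol | COc1cc(CC[C@H]2C[C@@H](O)C[C@@H](c3cc(OCc4ccccc4)c(O)c(OC)c3)O2)ccc1OCc1ccccc1 | intermediate
11 | (2S,4S,6S)‑2‑[3‑(benzyloxy)‑4‑hydroxy‑5‑methoxyphenyl]‑6‑{2‑[4‑(benzyloxy)‑3‑methoxyphenyl]ethyl}oxan‑4‑yl 4‑nitrobenzoate | COc1cc(CC[C@H]2C[C@H](OC(=O)c3ccc(cc3)[N+](=O)[O-])C[C@@H](c3cc(OCc4ccccc4)c(O)c(OC)c3)O2)ccc1OCc1ccccc1 | intermediate
12 | (2S,4S,6S)‑2‑[3‑(benzyloxy)‑4‑hydroxy‑5‑methoxyphenyl]‑6‑{2‑[4‑(benzyloxy)‑3‑methoxyphenyl]ethyl}oxan‑4‑ol | COc1cc(CC[C@H]2C[C@H](O)C[C@@H](c3cc(OCc4ccccc4)c(O)c(OC)c3)O2)ccc1OCc1ccccc1 | intermediate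
13 | (2S,4S,6S)‑2‑(3,4‑dihydroxy‑5‑methoxyphenyl)‑6‑[2‑(4‑hydroxy‑3‑methoxyphenyl)ethyl]oxan‑4‑ol | COc1cc(CC[C@H]2C[C@H](O)C[C@@H](c3cc(O)c(O)c(OC)c3)O2)ccc1O | target

## Step count and risk

Total steps: 9. Longest linear sequence: 8 (steps 2 to 9, from 3 and 4); step 1 is a one‑step branch.

**Step 6 (key step).** The likely failure is loss of material at the quinone methide stage: oligomerisation, tautomerisation to the styrene, or further oxidation of the product, whose C2–H is again para to the phenol. Fallback: set out from 8 and push the oxidation deliberately to the ketone level. DDQ in aqueous dioxane (benzylic oxidation para to a phenol) would give (3R,5S)‑1‑[3‑(benzyloxy)‑4‑hydroxy‑5‑methoxyphenyl]‑7‑[4‑(benzyloxy)‑3‑methoxyphenyl]‑3,5‑dihydroxyheptan‑1‑one F1, which rests as its hemiketal with O5. Reductive etherification (Et3SiH, BF3·OEt2, CH2Cl2–MeCN, −40 °C) then closes the ring under kinetic control, hydride adding axially to the cyclic oxocarbenium ion, and the route is rejoined at 10.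

**Step 7.** The likely failures are participation of the free ring A phenol (O‑alkylation or acylation) and elimination of the oxyphosphonium group to a dihydropyran. Fallback: from 10, benzylate the phenol (BnBr, K2CO3, acetone) to (2S,4R,6S)‑2‑[3,4‑bis(benzyloxy)‑5‑methoxyphenyl]‑6‑{2‑[4‑(benzyloxy)‑3‑methoxyphenyl]ethyl}oxan‑4‑ol F2. Oxidise with Dess–Martin periodinane to (2S,6S)‑2‑[3,4‑bis(benzyloxy)‑5‑methoxyphenyl]‑6‑{2‑[4‑(benzyloxy)‑3‑methoxyphenyl]ethyl}oxan‑4‑one F3, kept away from base. Reduce with L‑Selectride at −78 °C (equatorial attack) to (2S,4S,6S)‑2‑[3,4‑bis(benzyloxy)‑5‑methoxyphenyl]‑6‑{2‑[4‑(benzyloxy)‑3‑methoxyphenyl]ethyl}oxan‑4‑ol F4. Hydrogenolysis (H2, Pd/C) of F4 rejoins the route at 13.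

**Step 1.** The likely failure is loss of regiocontrol (benzylation at O4, or at both oxygens). Fallback: from 1, allylate the more acidic O4 selectively (allyl bromide, Li2CO3, DMF) to 4‑(allyloxy)‑3‑hydroxy‑5‑methoxybenzaldehyde F5. Benzylate O3 (BnBr, K2CO3) to 4‑(allyloxy)‑3‑(benzyloxy)‑5‑methoxybenzaldehyde F6. Remove the allyl group with Pd(PPh3)4 (zerovalent palladium) and morpholine, rejoining the route at 2.

**Step 2.** The likely failure is double condensation of 3 to the symmetrical curcuminoid, which lowers throughput and complicates purification. Fallback: a route with one alkene fewer, setting out from 2 and commercial zingerone, 4‑(4‑hydroxy‑3‑methoxyphenyl)butan‑2‑one F7. O‑Benzylation (BnBr, K2CO3) gives 4‑[4‑(benzyloxy)‑3‑methoxyphenyl]butan‑2‑one F8. Claisen condensation with ethyl acetate (NaH, THF) at the methyl group gives 6‑[4‑(benzyloxy)‑3‑methoxyphenyl]hexane‑2,4‑dione F9. Boron‑mediated aldol condensation with 2 gives (1E)‑1‑[3‑(benzyloxy)‑4‑hydroxy‑5‑methoxyphenyl]‑7‑[4‑(benzyloxy)‑3‑methoxyphenyl]hept‑1‑ene‑3,5‑dione F10. Hydrogenation as in step 4 rejoins the route at 7.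

**Step 9.** The likely failure is reductive cleavage of the benzylic O1–C2 bond once the benzyl ethers are gone, opening the ring. Fallback: from 12, switch from reductive to Lewis‑acid debenzylation (BCl3, pentamethylbenzene as cation scavenger, CH2Cl2, −78 °C), which gives 13 directly. No reductant is present, so if the ring bond ionises it can only reclose to the same cis isomer. This fallback makes no new compound (entry F0).

## Further compounds

F1 | step 6 | (3R,5S)‑1‑[3‑(benzyloxy)‑4‑hydroxy‑5‑methoxyphenyl]‑7‑[4‑(benzyloxy)‑3‑methoxyphenyl]‑3,5‑dihydroxyheptan‑1‑one | COc1cc(CC[C@H](O)C[C@@H](O)CC(=O)c2cc(OCc3ccccc3)c(O)c(OC)c2)ccc1OCc1ccccc1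
F2 | step 7 | (2S,4R,6S)‑2‑[3,4‑bis(benzyloxy)‑5‑methoxyphenyl]‑6‑{2‑[4‑(benzyloxy)‑3‑methoxyphenyl]ethyl}oxan‑4‑ol | COc1cc(CC[C@H]2C[C@@H](O)C[C@@H](c3cc(OCc4ccccc4)c(OCc4ccccc4)c(OC)c3)O2)ccc1OCc1ccccc1
F3 | step 7 | (2S,6S)‑2‑[3,4‑bis(benzyloxy)‑5‑methoxyphenyl]‑6‑{2‑[4‑(benzyloxy)‑3‑methoxyphenyl]ethyl}oxan‑4‑one | COc1cc(CC[C@H]2CC(=O)C[C@@H](c3cc(OCc4ccccc4)c(OCc4ccccc4)c(OC)c3)O2)ccc1OCc1ccccc1
F4 | step 7 | (2S,4S,6S)‑2‑[3,4‑bis(benzyloxy)‑5‑methoxyphenyl]‑6‑{2‑[4‑(benzyloxy)‑3‑methoxyphenyl]ethyl}oxan‑4‑ol | COc1cc(CC[C@H]2C[C@H](O)C[C@@H](c3cc(OCc4ccccc4)c(OCc4ccccc4)c(OC)c3)O2)ccc1OCc1ccccc1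
F5 | step 1 | 4‑(allyloxy)‑3‑hydroxy‑5‑methoxybenzaldehyde | COc1cc(C=O)cc(O)c1OCC=C
F6 | step 1 | 4‑(allyloxy)‑3‑(benzyloxy)‑5‑methoxybenzaldehyde | COc1cc(C=O)cc(OCc2ccccc2)c1OCC=C
F7 | step 2 | zingerone, 4‑(4‑hydroxy‑3‑methoxyphenyl)butan‑2‑one | COc1cc(CCC(C)=O)ccc1O
F8 | step 2 | 4‑[4‑(benzyloxy)‑3‑methoxyphenyl]butan‑2‑one | COc1cc(CCC(C)=O)ccc1OCc1ccccc1
F9 | step 2 | 6‑[4‑(benzyloxy)‑3‑methoxyphenyl]hexane‑2,4‑dione | COc1cc(CCC(=O)CC(C)=O)ccc1OCc1ccccc1
F10 | step 2 | (1E)‑1‑[3‑(benzyloxy)‑4‑hydroxy‑5‑methoxyphenyl]‑7‑[4‑(benzyloxy)‑3‑methoxyphenyl]hept‑1‑ene‑3,5‑dione | COc1cc(CCC(=O)CC(=O)/C=C/c2cc(OCc3ccccc3)c(O)c(OC)c2)ccc1OCc1ccccc1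
F0 | step 9 | none | none
A1 | alternative 1 | (1E,5S)‑1‑[3‑(benzyloxy)‑4‑hydroxy‑5‑methoxyphenyl]‑7‑[4‑(benzyloxy)‑3‑methoxyphenyl]‑5‑hydroxyhept‑1‑en‑3‑one | COc1cc(CC[C@H](O)CC(=O)/C=C/c2cc(OCc3ccccc3)c(O)c(OC)c2)ccc1OCc1ccccc1
A2 | alternative 1 | (2S,6S)‑2‑[3‑(benzyloxy)‑4‑hydroxy‑5‑methoxyphenyl]‑6‑{2‑[4‑(benzyloxy)‑3‑methoxyphenyl]ethyl}oxan‑4‑one | COc1cc(CC[C@H]2CC(=O)C[C@@H](c3cc(OCc4ccccc4)c(O)c(OC)c3)O2)ccc1OCc1ccccc1
A3 | alternative 2 | (3S)‑1‑[4‑(benzyloxy)‑3‑methoxyphenyl]hex‑5‑en‑3‑ol | COc1cc(CC[C@H](O)CC=C)ccc1OCc1ccccc1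
A4 | alternative 3 | (5S)‑1‑[3‑(benzyloxy)‑4‑hydroxy‑5‑methoxyphenyl]‑7‑[4‑(benzyloxy)‑3‑methoxyphenyl]‑5‑hydroxyheptan‑3‑one | COc1cc(CC[C@H](O)CC(=O)CCc2cc(OCc3ccccc3)c(O)c(OC)c2)ccc1OCc1ccccc1
A5 | alternative 3 | (3R,5S)‑1‑[3‑(benzyloxy)‑4‑hydroxy‑5‑methoxyphenyl]‑7‑[4‑(benzyloxy)‑3‑methoxyphenyl]heptane‑3,5‑diol | COc1cc(CC[C@H](O)C[C@H](O)CCc2cc(OCc3ccccc3)c(O)c(OC)c2)ccc1OCc1ccccc1
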